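The dihydropyranone ring (O1, C2 with the methyl group, C3, C4=O, C5, C6 on the coumarin) is cut at C4–C5 and O1–C2. Its O1–C6=C5 edge is the enol of the acetyl group of a 3-acetylcoumarin, a C,O-dinucleophile used as its silyl enol ether; C4–C3–C2 is (S)-3-(tosyloxy)butanoyl chloride, a chiral-pool dielectrophile. In one flask, C-acylation gives a β-diketone whose enolate oxygen displaces the tosylate (6-exo-tet, inversion), closing the ring and setting C2 as R. The acetylcoumarin comes from Knoevenagel condensation of a lactol made by carboxylate-directed C–H alkylation of a benzoic acid with (S)-propylene oxide.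

Key step: step 10

Remark: 2,4-dimethoxy-3-methylbenzoic acid, (S)-propylene oxide and tert-butyl (3S)-3-hydroxybutanoate are taken as catalogue compounds; lactol 8 is drawn closed and is assumed to react through its open hydroxy-aldehyde tautomer.

**Step 1**
Reactants: 1 2,4-dimethoxy-3-methylbenzoic acid; 2 (S)-propylene oxide
Product: 4 (3S)-6,8-dimethoxy-3,7-dimethylisochroman-1-one, via ortho-alkylated hydroxy acid 3 (not isolated)
Conditions: Pd(OAc)2 (5 mol%), N-acetyl-L-tert-leucine (10 mol%), KOAc, (CF3)2CHOH, 60 °C, sealed tube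
Reagents that add atoms: none
Why: Carboxylate-directed ortho C–H alkylation of a benzoic acid with an epoxide by divalent palladium, followed by lactonisation, should occur at C6–H (the only ortho C–H) with opening of the epoxide at its CH2 terminus, so the 3S centre is carried over untouched from the chiral pool.

**Step 2**
Reactants: 4 (3S)-6,8-dimethoxy-3,7-dimethylisochroman-1-one
Product: 5 (3S)-5-bromo-6,8-dimethoxy-3,7-dimethylisochroman-1-one
Conditions: N-bromosuccinimide, MeCN, 0 °C → rt, dark
Reagents that add atoms: N-bromosuccinimide O=C1CCC(=O)N1Br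
Why: Electrophilic aromatic bromination should go to C5, the only free ring position, which is ortho and para to the two methoxy groups and meta to the lactone carbonyl.

**Step 3**
Reactants: 5 (3S)-5-bromo-6,8-dimethoxy-3,7-dimethylisochroman-1-one
Product: 6 (3S)-6,8-dimethoxy-3,5,7-trimethylisochroman-1-one
Conditions: MeB(OH)2, Pd(OAc)2 (5 mol%), 2-dicyclohexylphosphino-2',6'-dimethoxybiphenyl (10 mol%), K3PO4, toluene/H2O, 100 °C
Reagents that add atoms: methylboronic acid CB(O)O
Why: Suzuki–Miyaura methylation with a bulky electron-rich biaryl phosphine should couple the di-ortho-substituted aryl bromide, and any lactone opened by the base recloses on acidic work-up.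

**Step 4**
Reactants: 6 (3S)-6,8-dimethoxy-3,5,7-trimethylisochroman-1-one
Product: 7 (3S)-6,8-dihydroxy-3,5,7-trimethylisochroman-1-one
Conditions: BBr3 (4 equiv), CH2Cl2, −78 °C → rt; H2O
Reagents that add atoms: none
Why: Lewis-acid cleavage of aryl methyl ethers with BBr3 should free both phenols (the C8 ether assisted by chelation to the carbonyl) while the secondary alkyl lactone C–O bond and the stereocentre stay intact.

**Step 5**
Reactants: 7 (3S)-6,8-dihydroxy-3,5,7-trimethylisochroman-1-one
Product: 8 (3S)-3,5,7-trimethylisochromane-1,6,8-triol (lactol; mixture of C1 epimers)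
Conditions: i-Bu2AlH (3.5 equiv), CH2Cl2/THF, −78 °C; aq. potassium sodium tartrate
Reagents that add atoms: none
Why: Partial reduction of a lactone to a lactol with i-Bu2AlH at low temperature should stop at the aluminium hemiacetal, which is held by chelation to the neighbouring aluminium phenoxide until work-up.

**Step 6**
Reactants: 8 (3S)-3,5,7-trimethylisochromane-1,6,8-triol; 9 ethyl acetoacetate
Product: 11 3-acetyl-7-hydroxy-5-[(2S)-2-hydroxypropyl]-6,8-dimethyl-2H-chromen-2-one, via Knoevenagel adduct 10 (not isolated)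
Conditions: piperidine (20 mol%), AcOH (20 mol%), EtOH, 60 °C
Reagents that add atoms: none
Why: Knoevenagel condensation of the open salicylaldehyde tautomer of the lactol with the β-keto ester, followed by lactonisation of the ortho phenol onto the ethyl ester (classical 3-acetylcoumarin synthesis), should be driven by formation of the coumarin and leaves the carbinol centre untouched.

**Step 7**
Reactants: 11 3-acetyl-7-hydroxy-5-[(2S)-2-hydroxypropyl]-6,8-dimethyl-2H-chromen-2-one
Product: 12 7-[(tert-butyldimethylsilyl)oxy]-5-{(2S)-2-[(tert-butyldimethylsilyl)oxy]propyl}-3-{1-[(tert-butyldimethylsilyl)oxy]ethenyl}-6,8-dimethyl-2H-chromen-2-one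
Conditions: TBSOTf (4 equiv), Et3N (6 equiv), CH2Cl2, 0 °C → rt
Reagents that add atoms: tert-butyldimethylsilyl trifluoromethanesulfonate CC(C)(C)[Si](C)(C)OS(=O)(=O)C(F)(F)F
Why: Silyl triflate with an amine base should silylate the hindered phenol and the secondary alcohol and convert the methyl ketone into its silyl enol ether (soft enolisation) in one operation, giving both protection and the nucleophile for the key step.

**Step 8**
Reactants: 13 tert-butyl (3S)-3-hydroxybutanoate
Product: 14 tert-butyl (3S)-3-{[(4-methylphenyl)sulfonyl]oxy}butanoate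
Conditions: TsCl, pyridine, CH2Cl2, 0 → 5 °C
Reagents that add atoms: 4-methylbenzenesulfonyl chloride Cc1ccc(cc1)S(=O)(=O)Cl
Why: O-sulfonylation of the secondary alcohol forms only an O–S bond, so the S configuration is retained, and cold pyridine is too weak a base to eliminate the β-tosylate.

**Step 9**
Reactants: 14 tert-butyl (3S)-3-{[(4-methylphenyl)sulfonyl]oxy}butanoate
Product: 16 (3S)-3-{[(4-methylphenyl)sulfonyl]oxy}butanoyl chloride, via free carboxylic acid 15 (not isolated)
Conditions: SOCl2 (neat), rt; excess SOCl2 removed in vacuo, product used crude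
Reagents that add atoms: thionyl chloride ClS(Cl)=O
Why: Acid-promoted cleavage of the tert-butyl ester by the HCl present in SOCl2 and chlorination of the liberated acid (direct tert-butyl ester to acid chloride conversion) proceed without base, so the β-tosylate should neither eliminate nor epimerise.

**Step 10**
Reactants: 12 7-[(tert-butyldimethylsilyl)oxy]-5-{(2S)-2-[(tert-butyldimethylsilyl)oxy]propyl}-3-{1-[(tert-butyldimethylsilyl)oxy]ethenyl}-6,8-dimethyl-2H-chromen-2-one; 16 (3S)-3-{[(4-methylphenyl)sulfonyl]oxy}butanoyl chloride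
Product: 18 7-[(tert-butyldimethylsilyl)oxy]-5-{(2S)-2-[(tert-butyldimethylsilyl)oxy]propyl}-6,8-dimethyl-3-[(2R)-2-methyl-4-oxo-3,4-dihydro-2H-pyran-6-yl]-2H-chromen-2-one, via tosyloxy diketone 17 (not isolated)
Conditions: ZnCl2 (20 mol%), CH2Cl2, −20 → 0 °C; then DMF, Cs2CO3 (4 equiv), 0 → 40 °C
Reagents that add atoms: none
Why: Proposed new method: the enol silane carbon C5 of 12 attacks the ZnCl2-activated acyl chloride 16 (Mukaiyama-type C-acylation with loss of TBSCl) to form C5–C4 and the β-diketone 17, and after Cs2CO3 is added the delocalised enolate attacks the tosylate-bearing C2 through the oxygen on C6 to form O1–C2. The closest known reactions are the ZnCl2-promoted acylation of ketone silyl enol ethers with acid chlorides to 1,3-diketones, the intramolecular O-alkylation of 1,3-dicarbonyl enolates, and the chroman-4-one synthesis from phenols and 3-halopropanoyl chlorides, which is the same C-acylation/O-alkylation annulation on an arene. The dihydropyranone ring closes in a 6-exo-tet mode with the enolate C5=C6 bond inside the ring, the only feasible closure because attack by C5 or by the C4 oxygen would give four-membered rings. C2 is the only new stereocentre and is set by the substrate: SN2 displacement inverts the S tosylate from the chiral pool to the R ether, independently of the remote carbinol centre. The step needs C- over O-acylation, which the Lewis acid and the soft enol silane carbon should secure, and substitution over β-elimination to a crotonyl ketone that would reclose without stereocontrol; this is addressed by forming 17 in the absence of base and then converting it fully into its monoanion, whose C3–H is no longer acidic, in a polar medium with a non-chelating cation.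

**Step 11**
Reactants: 18 7-[(tert-butyldimethylsilyl)oxy]-5-{(2S)-2-[(tert-butyldimethylsilyl)oxy]propyl}-6,8-dimethyl-3-[(2R)-2-methyl-4-oxo-3,4-dihydro-2H-pyran-6-yl]-2H-chromen-2-one
Product: 19 7-hydroxy-5-[(2S)-2-hydroxypropyl]-6,8-dimethyl-3-[(2R)-2-methyl-4-oxo-3,4-dihydro-2H-pyran-6-yl]-2H-chromen-2-one
Conditions: HF·pyridine, THF/pyridine, 0 °C → rt
Reagents that add atoms: none
Why: Fluoride-mediated desilylation under weakly acidic conditions should cleave the aryl and the secondary alkyl silyl ethers without the base-induced retro-oxa-Michael opening that could scramble C2 of the dihydropyranone.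

**Compound list**

1 | 2,4-dimethoxy-3-methylbenzoic acid | COc1ccc(C(=O)O)c(OC)c1C | starting material
2 | (S)-propylene oxide, (2S)-2-methyloxirane | C[C@H]1CO1 | starting material
3 | 6-[(2S)-2-hydroxypropyl]-2,4-dimethoxy-3-methylbenzoic acid (formed in the flask, not isolated) | C[C@H](O)Cc1cc(OC)c(C)c(OC)c1C(=O)O | intermediate
4 | (3S)-6,8-dimethoxy-3,7-dimethylisochroman-1-one | C[C@H]1Cc2cc(OC)c(C)c(OC)c2C(=O)O1 | intermediate
5 | (3S)-5-bromo-6,8-dimethoxy-3,7-dimethylisochroman-1-one | C[C@H]1Cc2c(Br)c(OC)c(C)c(OC)c2C(=O)O1 | intermediate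
6 | (3S)-6,8-dimethoxy-3,5,7-trimethylisochroman-1-one | C[C@H]1Cc2c(C)c(OC)c(C)c(OC)c2C(=O)O1 | intermediate
7 | (3S)-6,8-dihydroxy-3,5,7-trimethylisochroman-1-one | C[C@H]1Cc2c(C)c(O)c(C)c(O)c2C(=O)O1 | intermediate
8 | (3S)-3,5,7-trimethylisochromane-1,6,8-triol (lactol, C1 epimers; ring-chain tautomer of 2,4-dihydroxy-6-[(2S)-2-hydroxypropyl]-3,5-dimethylbenzaldehyde) | C[C@H]1Cc2c(C)c(O)c(C)c(O)c2C(O)O1 | intermediate
9 | ethyl acetoacetate | CCOC(=O)CC(C)=O | starting material
10 | ethyl 2-acetyl-3-{2,4-dihydroxy-6-[(2S)-2-hydroxypropyl]-3,5-dimethylphenyl}prop-2-enoate (formed in the flask, not isolated) | CCOC(=O)C(C(C)=O)=Cc1c(O)c(C)c(O)c(C)c1C[C@H](C)O | intermediate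
11 | 3-acetyl-7-hydroxy-5-[(2S)-2-hydroxypropyl]-6,8-dimethyl-2H-chromen-2-one | CC(=O)c1cc2c(C[C@H](C)O)c(C)c(O)c(C)c2oc1=O | intermediate
12 | 7-[(tert-butyldimethylsilyl)oxy]-5-{(2S)-2-[(tert-butyldimethylsilyl)oxy]propyl}-3-{1-[(tert-butyldimethylsilyl)oxy]ethenyl}-6,8-dimethyl-2H-chromen-2-one | C=C(O[Si](C)(C)C(C)(C)C)c1cc2c(C[C@H](C)O[Si](C)(C)C(C)(C)C)c(C)c(O[Si](C)(C)C(C)(C)C)c(C)c2oc1=O | intermediate
13 | tert-butyl (3S)-3-hydroxybutanoate | C[C@H](O)CC(=O)OC(C)(C)C | starting material
14 | tert-butyl (3S)-3-{[(4-methylphenyl)sulfonyl]oxy}butanoate | C[C@H](OS(=O)(=O)c1ccc(C)cc1)CC(=O)OC(C)(C)C | intermediate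
15 | (3S)-3-{[(4-methylphenyl)sulfonyl]oxy}butanoic acid (formed in the flask, not isolated) | C[C@H](OS(=O)(=O)c1ccc(C)cc1)CC(=O)O | intermediate
16 | (3S)-3-{[(4-methylphenyl)sulfonyl]oxy}butanoyl chloride | C[C@H](OS(=O)(=O)c1ccc(C)cc1)CC(=O)Cl | intermediate
17 | (2S)-6-{7-[(tert-butyldimethylsilyl)oxy]-5-{(2S)-2-[(tert-butyldimethylsilyl)oxy]propyl}-6,8-dimethyl-2-oxo-2H-chromen-3-yl}-4,6-dioxohexan-2-yl 4-methylbenzenesulfonate (formed in the flask, not isolated) | C[C@H](OS(=O)(=O)c1ccc(C)cc1)CC(=O)CC(=O)c1cc2c(C[C@H](C)O[Si](C)(C)C(C)(C)C)c(C)c(O[Si](C)(C)C(C)(C)C)c(C)c2oc1=O | intermediate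
18 | 7-[(tert-butyldimethylsilyl)oxy]-5-{(2S)-2-[(tert-butyldimethylsilyl)oxy]propyl}-6,8-dimethyl-3-[(2R)-2-methyl-4-oxo-3,4-dihydro-2H-pyran-6-yl]-2H-chromen-2-one | Cc1c(O[Si](C)(C)C(C)(C)C)c(C)c2oc(=O)c(C3=CC(=O)C[C@@H](C)O3)cc2c1C[C@H](C)O[Si](C)(C)C(C)(C)C | intermediate
19 | 7-hydroxy-5-[(2S)-2-hydroxypropyl]-6,8-dimethyl-3-[(2R)-2-methyl-4-oxo-3,4-dihydro-2H-pyran-6-yl]-2H-chromen-2-one | Cc1c(O)c(C)c2oc(=O)c(C3=CC(=O)C[C@@H](C)O3)cc2c1C[C@H](C)O | target

**Step count and risks**

Total step count: 11 (nine in the main line, two for the acyl chloride 16).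
Longest linear sequence: 9 steps (steps 1–7, 10 and 11, from compound 1).

Steps most likely to fail:

1. Step 10 (proposed new method). The configurational purity at C2 may erode if the β-tosyloxy acyl unit eliminates before or after C–C bond formation and the resulting enone recloses by unselective conjugate addition. O-acylation of the enol silane and acyl transfer to the silyl ether oxygens may also compete. The fallback uses known chemistry, sets out from 12 and returns at 19. Commercial methyl (3R)-3-hydroxybutanoate would be silylated (TBSCl, imidazole) to methyl (3R)-3-[(tert-butyldimethylsilyl)oxy]butanoate F1 and reduced with i-Bu2AlH at −78 °C to (3R)-3-[(tert-butyldimethylsilyl)oxy]butanal F2. Mukaiyama aldol addition of 12 to F2 (BF3·OEt2, CH2Cl2, −78 °C) should give the aldol adduct F3 as a mixture of carbinol epimers, and Dess–Martin periodinane should oxidise it to the silyloxy β-diketone F4. HF·pyridine followed by catalytic TsOH would remove the three silyl groups, and the freed δ-hydroxy-β-diketone should close to the cyclic hemiketal and lose water to give 19. The ring oxygen then comes from the R carbinol with retention.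

2. Step 1. Palladation of the electron-rich, ortho-substituted acid may be slow, so that opening of the epoxide by the carboxylate or by the solvent consumes the reagents before C–H alkylation occurs. The fallback sets out from 1 and returns at 4. Compound 1 would be converted ((COCl)2, cat. DMF; then Et2NH) into N,N-diethyl-2,4-dimethoxy-3-methylbenzamide F5. Amide-directed ortho-lithiation at C6 (s-BuLi, TMEDA, THF, −78 °C) and opening of 2 at its CH2 terminus in the presence of BF3·OEt2 should give N,N-diethyl-6-[(2S)-2-hydroxypropyl]-2,4-dimethoxy-3-methylbenzamide F6. Heating F6 with TsOH in toluene should lactonise it to 4.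

3. Step 5. The lactone may be over-reduced to the benzylic alcohol once the aluminium hemiacetal collapses, or the aluminium bis-phenoxide may precipitate and stall the reduction. The fallback sets out from 7 and returns at 8. Compound 7 would be reduced fully with LiAlH4 (THF, 0 °C → rt) to 4-(hydroxymethyl)-5-[(2S)-2-hydroxypropyl]-2,6-dimethylbenzene-1,3-diol F7. Activated MnO2 (acetone, rt) should then oxidise the benzylic alcohol selectively to the salicylaldehyde, which closes to 8.

**Further compounds**

F1 | step 10 | methyl (3R)-3-[(tert-butyldimethylsilyl)oxy]butanoate | C[C@@H](O[Si](C)(C)C(C)(C)C)CC(=O)OC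
F2 | step 10 | (3R)-3-[(tert-butyldimethylsilyl)oxy]butanal | C[C@@H](O[Si](C)(C)C(C)(C)C)CC=O
F3 | step 10 | 7-[(tert-butyldimethylsilyl)oxy]-3-{(5R)-5-[(tert-butyldimethylsilyl)oxy]-3-hydroxyhexanoyl}-5-{(2S)-2-[(tert-butyldimethylsilyl)oxy]propyl}-6,8-dimethyl-2H-chromen-2-one (aldol adduct, carbinol epimers) | C[C@@H](O[Si](C)(C)C(C)(C)C)CC(O)CC(=O)c1cc2c(C[C@H](C)O[Si](C)(C)C(C)(C)C)c(C)c(O[Si](C)(C)C(C)(C)C)c(C)c2oc1=O
F4 | step 10 | 7-[(tert-butyldimethylsilyl)oxy]-3-{(5R)-5-[(tert-butyldimethylsilyl)oxy]-3-oxohexanoyl}-5-{(2S)-2-[(tert-butyldimethylsilyl)oxy]propyl}-6,8-dimethyl-2H-chromen-2-one (silyloxy β-diketone) | C[C@@H](O[Si](C)(C)C(C)(C)C)CC(=O)CC(=O)c1cc2c(C[C@H](C)O[Si](C)(C)C(C)(C)C)c(C)c(O[Si](C)(C)C(C)(C)C)c(C)c2oc1=O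
F5 | step 1 | N,N-diethyl-2,4-dimethoxy-3-methylbenzamide | CCN(CC)C(=O)c1ccc(OC)c(C)c1OC
F6 | step 1 | N,N-diethyl-6-[(2S)-2-hydroxypropyl]-2,4-dimethoxy-3-methylbenzamide | CCN(CC)C(=O)c1c(C[C@H](C)O)cc(OC)c(C)c1OC
F7 | step 5 | 4-(hydroxymethyl)-5-[(2S)-2-hydroxypropyl]-2,6-dimethylbenzene-1,3-diol | C[C@H](O)Cc1c(C)c(O)c(C)c(O)c1CO
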